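**Retrosynthetic overview**

1. Rings are called A–E along the chain A–O–B–O–C–O–D–O–E (A = 3,5-dihydroxyphenoxy end, E = 2,4,6-trihydroxyphenyl end). No ring is built: all five are bought, only the four aryl C–O bonds are made, and 14 ⇐ 13 by global O-demethylation.
2. Key disconnection: C–O–D and D–O–E at the ring carbon flanked by two oxygens. This is the nucleophilic enol carbon (C-2) of a phloroglucinol, so it is brought in with reversed polarity as an electrophile. Bromo-aldehydes 2 and 8 are enolonium-type equivalents of a phloroglucinol C-2 cation; their CHO activates the C–Br bond and is a latent OH (Baeyer–Villiger/Dakin).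
3. Core: unprotected 2,6-dimethoxyhydroquinone (ring C). Its two OH groups are told apart by hindrance alone, so D and then B are attached in one pot without protecting groups.
4. A double Dakin oxidation unveils one OH on D and one on B; these are arylated in steric order (E, then A) in one pot.
5. Order of ring attachment: C → D → B → E → A; then Dakin on E and demethylation.

Assumption: 14 has no stereocentre and no configurationally stable axis (diaryl ethers rotate freely), so it is achiral and no step needs stereocontrol; 1, 2, 3, 8 and 9 are taken as catalogue compounds.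

**Route**

Step 1
Reactants: 1 2,6-dimethoxybenzene-1,4-diol; 2 2-bromo-3,5-dimethoxybenzaldehyde; 3 2-bromo-4,6-dimethoxybenzaldehyde
Product: 5 2-[4-(2-formyl-4,6-dimethoxyphenoxy)-2,6-dimethoxyphenoxy]-4,6-dimethoxybenzaldehyde, via hydroquinone mono-aryl ether 4 (not isolated)
Conditions: CuI (10 mol%), picolinic acid (20 mol%), K3PO4 (3.5 equiv), degassed DMSO, Ar, 1 : 2 = 1 : 1, 90 °C; then 3 (1.2 equiv), 110 °C
Reagents that add atoms: none
Why: Two Ullmann-type Cu-catalysed diaryl ether couplings in one pot: the ortho-formyl bromide 2 (the polarity-reversed phloroglucinol C-2 electrophile) reacts only at the unhindered, more acidic 4-OH of 1 because attack by the 1-OH would need a tetra-ortho-substituted ether, and the less hindered ortho-formyl bromide 3 then arylates the remaining 2,6-dimethoxy-flanked phenoxide; no stereocentre is formed.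

Step 2
Reactants: 5 2-[4-(2-formyl-4,6-dimethoxyphenoxy)-2,6-dimethoxyphenoxy]-4,6-dimethoxybenzaldehyde
Product: 7 2-[4-(2-hydroxy-4,6-dimethoxyphenoxy)-2,6-dimethoxyphenoxy]-4,6-dimethoxyphenol, via bis-formate 6 (not isolated)
Conditions: mCPBA (2.6 equiv), CH2Cl2, 0 °C → rt; then K2CO3, degassed MeOH, Ar, rt
Reagents that add atoms: mCPBA (3-chloroperoxybenzoic acid), O=C(OO)c1cccc(Cl)c1
Why: Double Baeyer–Villiger (Dakin-type) oxidation: each aldehyde has an ortho oxygen donor, so the aryl group migrates in the Criegee intermediate to give the aryl formate, which K2CO3/MeOH transesterifies to the phenol; 5 has no free phenol to over-oxidise.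

Step 3
Reactants: 7 2-[4-(2-hydroxy-4,6-dimethoxyphenoxy)-2,6-dimethoxyphenoxy]-4,6-dimethoxyphenol; 8 4-bromo-3,5-dimethoxybenzaldehyde; 9 1-iodo-3,5-dimethoxybenzene
Product: 11 4-[2-[4-[2-(3,5-dimethoxyphenoxy)-3,5-dimethoxyphenoxy]-3,5-dimethoxyphenoxy]-3,5-dimethoxyphenoxy]-3,5-dimethoxybenzaldehyde, via tetramer aldehyde 10 (not isolated)
Conditions: CuI (20 mol%), picolinic acid (40 mol%), K3PO4 (3.5 equiv), degassed DMSO, Ar, 8 (1.1 equiv), 105 °C; then 9 (2 equiv), 110 °C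
Reagents that add atoms: none
Why: Two Ullmann-type Cu-catalysed O-arylations in steric order: the di-ortho-methoxy, para-formyl-activated bromide 8 (again a phloroglucinol C-2 electrophile) couples only with the mono-ortho-substituted, more acidic ring-D phenol of 7 (the ring-B phenol would give a tetra-ortho-substituted ether), and the unhindered iodide 9 then arylates the remaining 2,6-disubstituted ring-B phenol.

Step 4
Reactants: 11 4-[2-[4-[2-(3,5-dimethoxyphenoxy)-3,5-dimethoxyphenoxy]-3,5-dimethoxyphenoxy]-3,5-dimethoxyphenoxy]-3,5-dimethoxybenzaldehyde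
Product: 13 4-[2-[4-[2-(3,5-dimethoxyphenoxy)-3,5-dimethoxyphenoxy]-3,5-dimethoxyphenoxy]-3,5-dimethoxyphenoxy]-3,5-dimethoxyphenol, via aryl formate 12 (not isolated)
Conditions: mCPBA (1.3 equiv), CH2Cl2, 0 °C → rt; then K2CO3, degassed MeOH, rt
Reagents that add atoms: mCPBA (3-chloroperoxybenzoic acid), O=C(OO)c1cccc(Cl)c1
Why: Baeyer–Villiger (Dakin-type) oxidation: the para-aryloxy group makes the aryl migrate, as with 4-aryloxy- and 3,4,5-trialkoxybenzaldehydes, and methanolysis of the formate frees the ring-E 4-OH; 11 carries no free phenol.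

Step 5
Reactants: 13 4-[2-[4-[2-(3,5-dimethoxyphenoxy)-3,5-dimethoxyphenoxy]-3,5-dimethoxyphenoxy]-3,5-dimethoxyphenoxy]-3,5-dimethoxyphenol
Product: 14 2-[2-[4-[2-(3,5-dihydroxyphenoxy)-3,5-dihydroxyphenoxy]-3,5-dihydroxyphenoxy]-3,5-dihydroxyphenoxy]benzene-1,3,5-triol (CNP0018313.0)
Conditions: BBr3 (25 equiv), CH2Cl2, −78 °C → rt; then MeOH, H2O; Sephadex LH-20 under Ar
Reagents that add atoms: none
Why: BBr3 aryl methyl ether cleavage (Lewis-acid O-demethylation): bromide attacks only the methyl carbons of the ArO(Me)–BBr2 adducts, the diaryl ether C–O bonds are inert, and hydrolysis of the borates frees all eleven phenols of the achiral target.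

**Compound list**

1 | 2,6-dimethoxybenzene-1,4-diol (ring C) | COc1cc(O)cc(OC)c1O | starting material
2 | 2-bromo-3,5-dimethoxybenzaldehyde (ring D unit) | O=Cc1cc(OC)cc(OC)c1Br | starting material
3 | 2-bromo-4,6-dimethoxybenzaldehyde (ring B unit) | O=Cc1c(Br)cc(OC)cc1OC | starting material
4 | 2-(4-hydroxy-3,5-dimethoxyphenoxy)-3,5-dimethoxybenzaldehyde | O=Cc1cc(OC)cc(OC)c1Oc1cc(OC)c(O)c(OC)c1 | intermediate (not isolated)
5 | 2-[4-(2-formyl-4,6-dimethoxyphenoxy)-2,6-dimethoxyphenoxy]-4,6-dimethoxybenzaldehyde | O=Cc1c(OC)cc(OC)cc1Oc1c(OC)cc(Oc2c(C=O)cc(OC)cc2OC)cc1OC | intermediate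
6 | 2-[4-(2-formyloxy-4,6-dimethoxyphenoxy)-2,6-dimethoxyphenoxy]-4,6-dimethoxyphenyl formate | O=COc1c(OC)cc(OC)cc1Oc1c(OC)cc(Oc2c(OC=O)cc(OC)cc2OC)cc1OC | intermediate (not isolated)
7 | 2-[4-(2-hydroxy-4,6-dimethoxyphenoxy)-2,6-dimethoxyphenoxy]-4,6-dimethoxyphenol | Oc1c(OC)cc(OC)cc1Oc1c(OC)cc(Oc2c(O)cc(OC)cc2OC)cc1OC | intermediate
8 | 4-bromo-3,5-dimethoxybenzaldehyde (ring E unit) | O=Cc1cc(OC)c(Br)c(OC)c1 | starting material
9 | 1-iodo-3,5-dimethoxybenzene (ring A unit) | COc1cc(I)cc(OC)c1 | starting material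
10 | 4-[2-[4-(2-hydroxy-3,5-dimethoxyphenoxy)-3,5-dimethoxyphenoxy]-3,5-dimethoxyphenoxy]-3,5-dimethoxybenzaldehyde | Oc1c(OC)cc(OC)cc1Oc1c(OC)cc(Oc2c(Oc3c(OC)cc(C=O)cc3OC)cc(OC)cc2OC)cc1OC | intermediate (not isolated)
11 | 4-[2-[4-[2-(3,5-dimethoxyphenoxy)-3,5-dimethoxyphenoxy]-3,5-dimethoxyphenoxy]-3,5-dimethoxyphenoxy]-3,5-dimethoxybenzaldehyde | COc1cc(OC)cc(Oc2c(OC)cc(OC)cc2Oc2c(OC)cc(Oc3c(Oc4c(OC)cc(C=O)cc4OC)cc(OC)cc3OC)cc2OC)c1 | intermediate
12 | 4-[2-[4-[2-(3,5-dimethoxyphenoxy)-3,5-dimethoxyphenoxy]-3,5-dimethoxyphenoxy]-3,5-dimethoxyphenoxy]-3,5-dimethoxyphenyl formate | COc1cc(OC)cc(Oc2c(OC)cc(OC)cc2Oc2c(OC)cc(Oc3c(Oc4c(OC)cc(OC=O)cc4OC)cc(OC)cc3OC)cc2OC)c1 | intermediate (not isolated)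
13 | 4-[2-[4-[2-(3,5-dimethoxyphenoxy)-3,5-dimethoxyphenoxy]-3,5-dimethoxyphenoxy]-3,5-dimethoxyphenoxy]-3,5-dimethoxyphenol | COc1cc(OC)cc(Oc2c(OC)cc(OC)cc2Oc2c(OC)cc(Oc3c(Oc4c(OC)cc(O)cc4OC)cc(OC)cc3OC)cc2OC)c1 | intermediate
14 | 2-[2-[4-[2-(3,5-dihydroxyphenoxy)-3,5-dihydroxyphenoxy]-3,5-dihydroxyphenoxy]-3,5-dihydroxyphenoxy]benzene-1,3,5-triol | Oc1cc(O)cc(Oc2c(O)cc(O)cc2Oc2c(O)cc(Oc3c(O)cc(O)cc3Oc3c(O)cc(O)cc3O)cc2O)c1 | target

**Step count and risks**

Total step count: 5. Longest linear sequence: 5 (linear from 1; 2, 3, 8 and 9 are bought).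

Steps most likely to fail:

Step 1 (one-pot double arylation of the unprotected hydroquinone): 1 can be oxidised to the quinone under basic Cu conditions, and any unreacted 1 gives mixed ethers with 3. Fallback, from 1 back to 5, with a protecting group and the two couplings in inverted order: benzylate the unhindered 4-OH of 1 (BnBr, K2CO3, acetone) to 4-(benzyloxy)-2,6-dimethoxyphenol F1. Couple its hindered phenol with 3 under the same Cu conditions to 2-[4-(benzyloxy)-2,6-dimethoxyphenoxy]-4,6-dimethoxybenzaldehyde F2. Remove the benzyl group (H2, Pd/C, EtOAc, 1 atm, stopped after 1 equiv H2) to 2-(4-hydroxy-2,6-dimethoxyphenoxy)-4,6-dimethoxybenzaldehyde F3, and couple this single unhindered phenol with 2 to reach 5.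

Step 3 (telling the two phenols of 7 apart with the hindered bromide 8): selectivity rests on sterics and acidity only. Fallback, from 5 back to 11, unmasking the phenols one at a time. Oxidise only the much more electron-rich 2,4,6-trioxygenated ring-B aldehyde of 5 (mCPBA 1.05 equiv, CH2Cl2, −20 °C) to 2-[4-(2-formyl-4,6-dimethoxyphenoxy)-2,6-dimethoxyphenoxy]-4,6-dimethoxyphenyl formate F4. Methanolyse it to 2-[4-(2-hydroxy-3,5-dimethoxyphenoxy)-3,5-dimethoxyphenoxy]-3,5-dimethoxybenzaldehyde F5. Arylate its only phenol with 9 (Cu conditions) to 2-[4-[2-(3,5-dimethoxyphenoxy)-3,5-dimethoxyphenoxy]-3,5-dimethoxyphenoxy]-3,5-dimethoxybenzaldehyde F6. Oxidise with mCPBA to 2-[4-[2-(3,5-dimethoxyphenoxy)-3,5-dimethoxyphenoxy]-3,5-dimethoxyphenoxy]-3,5-dimethoxyphenyl formate F7 and methanolyse to 2-[4-[2-(3,5-dimethoxyphenoxy)-3,5-dimethoxyphenoxy]-3,5-dimethoxyphenoxy]-3,5-dimethoxyphenol F8. Couple this single phenol with 8 to give 11.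

Step 5 (ten demethylations at once; the free undecaphenol is air-sensitive and hard to purify; partly demethylated borates may precipitate). Fallback, from 13 back to 14, isolating through a stable derivative. After BBr3 and removal of volatiles, acetylate the crude polyphenol directly (Ac2O, pyridine, DMAP) to the undeca-O-acetate of 14 F9. Purify on silica; under-demethylated acetates are separated and recycled. Deacetylate (cat. NaOMe, degassed MeOH, 0 °C, then H+ resin) to 14.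

**Further compounds**

F1 | step 1 | 4-(benzyloxy)-2,6-dimethoxyphenol | COc1cc(OCc2ccccc2)cc(OC)c1O
F2 | step 1 | 2-[4-(benzyloxy)-2,6-dimethoxyphenoxy]-4,6-dimethoxybenzaldehyde | O=Cc1c(OC)cc(OC)cc1Oc1c(OC)cc(OCc2ccccc2)cc1OC
F3 | step 1 | 2-(4-hydroxy-2,6-dimethoxyphenoxy)-4,6-dimethoxybenzaldehyde | O=Cc1c(OC)cc(OC)cc1Oc1c(OC)cc(O)cc1OC
F4 | step 3 | 2-[4-(2-formyl-4,6-dimethoxyphenoxy)-2,6-dimethoxyphenoxy]-4,6-dimethoxyphenyl formate | O=COc1c(OC)cc(OC)cc1Oc1c(OC)cc(Oc2c(C=O)cc(OC)cc2OC)cc1OC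
F5 | step 3 | 2-[4-(2-hydroxy-3,5-dimethoxyphenoxy)-3,5-dimethoxyphenoxy]-3,5-dimethoxybenzaldehyde | Oc1c(OC)cc(OC)cc1Oc1c(OC)cc(Oc2c(C=O)cc(OC)cc2OC)cc1OC
F6 | step 3 | 2-[4-[2-(3,5-dimethoxyphenoxy)-3,5-dimethoxyphenoxy]-3,5-dimethoxyphenoxy]-3,5-dimethoxybenzaldehyde | COc1cc(OC)cc(Oc2c(OC)cc(OC)cc2Oc2c(OC)cc(Oc3c(C=O)cc(OC)cc3OC)cc2OC)c1
F7 | step 3 | 2-[4-[2-(3,5-dimethoxyphenoxy)-3,5-dimethoxyphenoxy]-3,5-dimethoxyphenoxy]-3,5-dimethoxyphenyl formate | COc1cc(OC)cc(Oc2c(OC)cc(OC)cc2Oc2c(OC)cc(Oc3c(OC=O)cc(OC)cc3OC)cc2OC)c1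
F8 | step 3 | 2-[4-[2-(3,5-dimethoxyphenoxy)-3,5-dimethoxyphenoxy]-3,5-dimethoxyphenoxy]-3,5-dimethoxyphenol | COc1cc(OC)cc(Oc2c(OC)cc(OC)cc2Oc2c(OC)cc(Oc3c(O)cc(OC)cc3OC)cc2OC)c1
F9 | step 5 | undeca-O-acetate of 14 | CC(=O)Oc1cc(OC(C)=O)cc(Oc2c(OC(C)=O)cc(OC(C)=O)cc2Oc2c(OC(C)=O)cc(Oc3c(OC(C)=O)cc(OC(C)=O)cc3Oc3c(OC(C)=O)cc(OC(C)=O)cc3OC(C)=O)cc2OC(C)=O)c1
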